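## The problem

Target 17 (CNP0232913.0, achiral) is a diarylmethane. Ring A carries five contiguous substituents: C1 CH2OH, C2 the benzyl carbon, C3 and C4 hydroxyl, C5 bromine (C6 is H). Ring B is a plain 3-bromo-4-hydroxyphenyl group that can be bought as its aldehyde 1. The difficulty is the regiochemistry of ring A: electrophilic bromination of a finished catechol would go para to the C3 oxygen (C6) or onto ring B, so the C5 bromine and the two ortho benzylic carbons must be placed by construction. There is no stereocentre in the target; the bridge carbon is stereogenic only while it still carries oxygen, is made racemic, controls nothing and becomes CH2 in the last step. Three groups limit the conditions. The catechol is oxidized by air under base. The two aryl bromides exclude hydrogenolysis, dissolving metals and halogen–metal exchange. The C1 CH2OH lies para to the C4 hydroxyl, so in acid or hot base it ionizes to a quinone methide and is lost as an ether, a methyl group or an oligomer. The feature that opens the route is that C1 with its CH2O, C6–H, C5–Br and C4 are the atoms of 4-bromofurfuryl alcohol, that C2–C3 is a two-carbon unit at the alkyne oxidation level, and that bonding the CH2OH oxygen to the bridge carbon gives the five-membered ring of a 1,3-dihydroisobenzofuran (phthalan). A phenol next to the ring fusion of a phthalan is what the gold-catalysed isomerization of a furfuryl propargyl ether produces, so ring A, the phthalan ring and the C3 oxygen can arise in one step. Around that step three things remain: an ether that is both benzylic and propargylic must face a Lewis acid, the C4 oxygen must be introduced, and only one of the two benzylic C–O bonds of the phthalan may be cut.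

## Retrosynthesis

**17 from 16.** The bond between the bridge carbon and the ring oxygen of phthalan 16 is cut last; in the retrosynthetic sense the C1 CH2OH oxygen is tied to the bridge carbon. Of the two benzylic C–O bonds this one is secondary, diaryl-substituted and flanked by the para-hydroxyl of ring B and the ortho-hydroxyl of ring A, so it ionizes far more easily than the primary one. The precursor keeps the acid-sensitive para-hydroxybenzylic alcohol masked as an ether until the end. The forward reaction must ionize only the diarylmethyl carbon and deliver hydride there.

**16 from 15 and 13.** The ring B pivalate of 15 is removed, and before that the C4–O bond is cut, leading to monophenol 13. Carrying both oxygens through ring construction would require a 5-oxygenated furan, which is not a stable building block. In 13, C4 is the only unsubstituted carbon ortho to the C3 hydroxyl, so an ortho-selective oxygen transfer has one site. The phthalan ether shields the future CH2OH from the oxidant and the pivalate shields the ring B phenol. The forward reaction must stop at the catechol (ortho-quinone 14, reduced in the same flask).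

**13 from 10 (key disconnection).** Three bonds are cut: C1–C2, C3–C4 and C3–O. This dissolves both the benzene ring and the phthalan ring and leaves furfuryl propargyl ether 10, a 2,4-disubstituted furan tethered through oxygen to a terminal alkyne. Cutting only C1–C2 and C3–C4 (a furan Diels–Alder reaction) would need an activated alkyne and would leave a carbon substituent on C3. The gold-catalysed isomerization works with the terminal alkyne and moves the furan oxygen onto C3. The forward reaction needs the furan to attack the gold-bound alkyne faster than the benzylic and propargylic ether ionizes. A preformed monovalent gold complex, Ph3PAuNTf2, is therefore planned; oxophilic trivalent gold chloride, AuCl3, is avoided.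

**10 from 8.** Only the oxygen substituent of ring B changes: pivalate in 10, triisopropylsilyl ether in 8. A para-silyloxy group would stabilize a cation at the bridge carbon, which is the main way the key step could fail; an acyloxy group with the adjacent bromine removes that stabilization. The ester cannot be present earlier, because it would not survive the Grignard reagent and the alkoxide used to assemble 8. The cost is one step.

**8 from 4 and 7.** The ether C–O bond on the furfurylic side is cut, giving propargylic alcohol 4 as nucleophile and furfuryl bromide 7 as electrophile. The other C–O bond would require substitution at a carbon that is benzylic and propargylic, with ionization and allenyl by-products. The chosen cut is an SN2 reaction at a primary carbon.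

**4 from 2, 3 and 1; 7 from 6 and 5.** The C–C bond between the carbinol carbon and the alkyne is cut, giving silyl-protected aldehyde 2 (from commercial 1) and ethynylmagnesium bromide 3. Bromide 7 comes from alcohol 6, the reduction product of commercial 4-bromo-2-furaldehyde 5. All carbons of the target thus come from 1, 3 and 5.

## Roads not taken

Alternative 1: The cut removes both exocyclic C–C bonds of ring A at once, C1–carbinol carbon and C2–bridge carbon, and leaves a 3,4-dioxygenated benzyne. Fluoride would release the C1–C2 aryne from 2,2-dimethyl-5-(trimethylsilyl)-1,3-benzodioxol-4-yl triflate A1. tert-Butyl isocyanide A2 would add at C1, the aryne carbon remote from the acetal oxygen. The C2 aryl anion would add to 3-bromo-4-methoxybenzaldehyde A3, and the alkoxide would close onto the nitrilium carbon to give iminolactone A4.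
- Merits: the route is convergent, the catechol is present from the start, the adjacent oxygen steers the aryne addition the right way, and one step sets both benzylic carbons.
- Weak points: A4 has no bromine on C5. It would have to come from late electrophilic substitution, where C6 (para to the C3 oxygen) and the position ortho to the methoxy group of ring B compete. A1 needs its own multistep preparation. C1 arrives at the carboxylic acid oxidation level, so imidate hydrolysis and two reductions follow. The aryl methyl ether must be cleaved with a strong Lewis acid next to ionizable benzylic positions.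
- Comparison: this road is more convergent and reaches the carbon skeleton faster. The chosen plan sets against it that the C5 bromine is built into the furan, that no electrophilic bromination is needed and that all deprotections are mild.

Alternative 2: Here ring B is disconnected, at C1'–C6' and C2'–C3'. The enamine formed from a secondary amine and methyl 5-bromo-3,4-dimethoxy-2-(3-oxopropyl)benzoate A5 would add at its alpha carbon to methyl vinyl ketone A6, and aldol condensation would close cyclohexenone A7. Dehydrogenation to the phenol, ortho-bromination of ring B, ester reduction and cleavage of two methyl ethers would follow.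
- Merits: only classical, metal-free carbonyl chemistry is used, and bromination of ring B after aromatization has its para position blocked.
- Weak points: the ring-forming step is spent on the ring that can be bought, while the real problem, pentasubstituted ring A, is left unsolved inside A5. The stereocentre of A7 is made and then destroyed. The dehydrogenation and the double demethylation are harsh for a para-hydroxybenzylic alcohol.
- Comparison: each step of this road is more predictable than a gold-catalysed isomerization of an untested furan. The chosen plan sets against it that it constructs the difficult ring from three commercial compounds and buys the easy one.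

Alternative 3: Ring A is cut at C1–C2 and C5–C6. 5-(3-Bromo-4-methoxyphenyl)pentane-2,3-dione A8 would be converted into its bis(trimethylsilyl) dienol ether A9, which would add to methyl propiolate A10 to give cyclohexa-1,4-diene A11. Dehydrogenation, bromination at C5, ester reduction and demethylation would follow.
- Merits: both catechol oxygens and the C1 carbon arrive in the ring-forming step, and no separate oxygenation is needed. In that respect this road is better than the chosen one.
- Weak points: A9 requires double enolization of an unsymmetrical diketone with defined regiochemistry and alkene geometry. The two silyloxy groups oppose each other, so the required orientation rests only on the weak bias of the terminal alkyl group. After aromatization the C5 bromine must again be introduced by electrophilic substitution, in competition with ring B.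
- Comparison: the chosen plan sets against the saved oxygenation step a tether that fixes which carbons join and a bromine that is in place before the ring exists.

Key step: step 7

## Route

Remarks on the chemistry:
- Compounds 1, 3 (as its THF solution) and 5 are taken to be commercially available.
- Gold-bound species of the catalytic cycle (the cyclopropyl carbene and the enal carbene) are described in words; the metal-free intermediates 11 and 12 are numbered.
- Alkoxide and phenoxide salts formed and consumed within one operation are not numbered separately.

Step 1
Reactants: 1 3-bromo-4-hydroxybenzaldehyde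
Product: 2 3-bromo-4-[(triisopropylsilyl)oxy]benzaldehyde
Conditions: TIPSCl, imidazole, DMF, rt
Reagents that add atoms: triisopropylsilyl chloride, CC(C)[Si](Cl)(C(C)C)C(C)C
Why: Imidazole-assisted silylation of a phenol. The bulky silyl ether is chosen because it withstands the Grignard reagent of step 2 and the alkoxide of step 5, which an aryl ester would not.

Step 2
Reactants: 2 3-bromo-4-[(triisopropylsilyl)oxy]benzaldehyde; 3 ethynylmagnesium bromide
Product: 4 racemic 1-{3-bromo-4-[(triisopropylsilyl)oxy]phenyl}prop-2-yn-1-ol
Conditions: THF, −78 to 0 °C; aq. NH4Cl
Reagents that add atoms: none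
Why: 1,2-Addition of an alkynyl Grignard reagent to an aromatic aldehyde; the aryl bromide and the silyl ether are inert at low temperature. The carbinol carbon is made racemic on purpose, since it becomes the CH2 bridge in step 10.

Step 3
Reactants: 5 4-bromo-2-furaldehyde
Product: 6 (4-bromofuran-2-yl)methanol
Conditions: NaBH4, MeOH, 0 °C
Reagents that add atoms: none
Why: Sodium borohydride reduction of an aldehyde; the bromofuran is untouched.

Step 4
Reactants: 6 (4-bromofuran-2-yl)methanol
Product: 7 4-bromo-2-(bromomethyl)furan
Conditions: PBr3 (0.4 equiv), Et2O, 0 °C; cold aq. NaHCO3 wash, dried solution used at once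
Reagents that add atoms: phosphorus tribromide, BrP(Br)Br
Why: Conversion of a primary furfurylic alcohol into the bromide with PBr3 (phosphite ester, then SN2 by bromide). The ring bromine lowers the electron density of the furan and slows the self-condensation typical of furfuryl halides.

Step 5
Reactants: 4 racemic 1-{3-bromo-4-[(triisopropylsilyl)oxy]phenyl}prop-2-yn-1-ol; 7 4-bromo-2-(bromomethyl)furan
Product: 8 racemic (4-bromofuran-2-yl)methyl 1-{3-bromo-4-[(triisopropylsilyl)oxy]phenyl}prop-2-yn-1-yl ether
Conditions: NaH, THF, 0 °C; then 7, Bu4NI (cat.), 0 °C to rt
Reagents that add atoms: none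
Why: Williamson ether synthesis: the sodium alkoxide of 4 displaces bromide from the primary furfurylic carbon of 7 (SN2, iodide catalysis). The alkoxide is too weak a base to deprotonate the alkyne, and the hindered aryl silyl ether resists it.

Step 6
Reactants: 8 racemic (4-bromofuran-2-yl)methyl 1-{3-bromo-4-[(triisopropylsilyl)oxy]phenyl}prop-2-yn-1-yl ether
Product: 10 racemic 2-bromo-4-{1-[(4-bromofuran-2-yl)methoxy]prop-2-yn-1-yl}phenyl pivalate, via phenoxide 9 (not isolated)
Conditions: TBAF, THF, 0 °C; then PivCl, DMAP (cat.), 0 °C to rt
Reagents that add atoms: pivaloyl chloride, CC(C)(C)C(Cl)=O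
Why: Fluoride cleavage of the aryl silyl ether and acylation of the resulting phenoxide in the same flask. It replaces the para electron donor on ring B by an acyloxy group just before the Lewis-acid step, so that the benzylic and propargylic C–O bond is no longer prone to ionization; the hindered pivalate does not migrate to hydroxyl groups formed later.

Step 7
Reactants: 10 racemic 2-bromo-4-{1-[(4-bromofuran-2-yl)methoxy]prop-2-yn-1-yl}phenyl pivalate
Product: 13 racemic 6-bromo-3-[3-bromo-4-(pivaloyloxy)phenyl]-1,3-dihydroisobenzofuran-4-ol, via oxepine 11 (not isolated), via arene oxide 12 (not isolated)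
Conditions: Ph3PAuNTf2 (5 mol %), CH2Cl2, rt
Reagents that add atoms: none
Why: Gold-catalysed furan–yne isomerization to a phenol, the reaction type established for furfuryl propargyl ethers and applied here to a new member of that class. The cationic monovalent gold centre activates the terminal alkyne, and the furan carbon that carries the tether attacks the internal alkyne carbon in a 5-exo-dig closure, which forms C1–C2, closes the five-membered phthalan ring and leaves a cyclopropyl gold carbene. Cleavage of the furan C–O bond opens this to a gold carbene conjugated with a Z-enal, whose carbonyl oxygen adds to the carbene carbon (C3–O) in a seven-membered closure and releases oxepine 11 and the catalyst. 6π-Electrocyclization of 11 forms C3–C4 and closes the six-membered carbocycle as arene oxide 12; cleavage of its C4–O bond followed by aromatization gives phenol 13 with the hydroxyl on C3. No stereocentre is set under control: the bridge carbon stays racemic and the diastereomers of 12 converge on one arene. The tether decides which carbons join, so the selectivity that matters is cyclization against ionization of the benzylic and propargylic C–O bond; the pivaloyloxy and bromo substituents of ring B withdraw the stabilization such a cation would need, and the preformed, silver-free and acid-free catalyst in CH2Cl2 offers no strong oxophilic Lewis acid. If the epoxide were to open the other way, the hydroxyl would sit on C4 and step 8 would still lead to quinone 14.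

Step 8
Reactants: 13 racemic 6-bromo-3-[3-bromo-4-(pivaloyloxy)phenyl]-1,3-dihydroisobenzofuran-4-ol
Product: 15 racemic 6-bromo-3-[3-bromo-4-(pivaloyloxy)phenyl]-1,3-dihydroisobenzofuran-4,5-diol, via ortho-quinone 14 (not isolated)
Conditions: IBX, DMF, rt; then aq. Na2S2O4
Reagents that add atoms: 2-iodoxybenzoic acid (IBX), O=C1OI(=O)(O)c2ccccc12
Why: Ortho-oxygenation of a phenol with IBX: the phenol binds to pentavalent iodine and oxygen is delivered intramolecularly to the ortho carbon. C4 is the only unsubstituted ortho position, so quinone 14 forms regioselectively and is reduced by dithionite before it can decompose. The cyclic ether keeps the future benzylic alcohol away from the oxidant and the pivalate shields the ring B phenol.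

Step 9
Reactants: 15 racemic 6-bromo-3-[3-bromo-4-(pivaloyloxy)phenyl]-1,3-dihydroisobenzofuran-4,5-diol
Product: 16 racemic 6-bromo-3-(3-bromo-4-hydroxyphenyl)-1,3-dihydroisobenzofuran-4,5-diol
Conditions: K2CO3, MeOH (degassed), rt
Reagents that add atoms: none
Why: Carbonate-catalysed methanolysis (transesterification) of an aryl ester, run under argon so that the catecholate is not oxidized. It frees the para-hydroxyl of ring B, the donor that makes the next ionization easy.

Step 10
Reactants: 16 racemic 6-bromo-3-(3-bromo-4-hydroxyphenyl)-1,3-dihydroisobenzofuran-4,5-diol
Product: 17 6-bromo-3-(3-bromo-4-hydroxybenzyl)-4-(hydroxymethyl)benzene-1,2-diol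
Conditions: Et3SiH, TFA, CH2Cl2, −20 to 0 °C; aq. NaHCO3
Reagents that add atoms: none
Why: Ionic hydrogenation: protonation of the ring oxygen and ionization at the diarylmethyl carbon, which is stabilized by the para-hydroxyl of ring B and the ortho-hydroxyl of ring A, then hydride transfer from the silane. The primary benzylic C–O bond is much harder to ionize (primary carbon, meta bromine) and at low temperature with limited acid should remain as the CH2OH group. The stereocentre is removed.

## Compound list

1 | 3-bromo-4-hydroxybenzaldehyde | O=Cc1ccc(O)c(Br)c1 | starting material
2 | 3-bromo-4-[(triisopropylsilyl)oxy]benzaldehyde | CC(C)[Si](Oc1ccc(C=O)cc1Br)(C(C)C)C(C)C | intermediate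
3 | ethynylmagnesium bromide | C#C[Mg]Br | starting material
4 | racemic 1-{3-bromo-4-[(triisopropylsilyl)oxy]phenyl}prop-2-yn-1-ol | CC(C)[Si](Oc1ccc(cc1Br)C(O)C#C)(C(C)C)C(C)C | intermediate
5 | 4-bromo-2-furaldehyde | O=Cc1cc(Br)co1 | starting material
6 | (4-bromofuran-2-yl)methanol | OCc1cc(Br)co1 | intermediate
7 | 4-bromo-2-(bromomethyl)furan | BrCc1cc(Br)co1 | intermediate
8 | racemic (4-bromofuran-2-yl)methyl 1-{3-bromo-4-[(triisopropylsilyl)oxy]phenyl}prop-2-yn-1-yl ether | CC(C)[Si](Oc1ccc(cc1Br)C(C#C)OCc1cc(Br)co1)(C(C)C)C(C)C | intermediate
9 | racemic tetrabutylammonium 2-bromo-4-{1-[(4-bromofuran-2-yl)methoxy]prop-2-yn-1-yl}phenoxide | [O-]c1ccc(cc1Br)C(C#C)OCc1cc(Br)co1.CCCC[N+](CCCC)(CCCC)CCCC | intermediate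
10 | racemic 2-bromo-4-{1-[(4-bromofuran-2-yl)methoxy]prop-2-yn-1-yl}phenyl pivalate | CC(C)(C)C(=O)Oc1ccc(cc1Br)C(C#C)OCc1cc(Br)co1 | intermediate
11 | racemic oxepine: 1,3-dihydrofuro[3,4-c]oxepine with the 3-bromo-4-(pivaloyloxy)phenyl group on the dihydrofuran CH carbon, the oxepine oxygen linking future C3 and C4, and bromine on future C5 | CC(C)(C)C(=O)Oc1ccc(cc1Br)C1OCC2=CC(Br)=COC=C12 | intermediate
12 | arene oxide: 6-bromo-3-[3-bromo-4-(pivaloyloxy)phenyl]-4,5-epoxy-1,3,4,5-tetrahydroisobenzofuran (racemic, mixture of diastereomers) | CC(C)(C)C(=O)Oc1ccc(cc1Br)C1OCC2=C1C1OC1C(Br)=C2 | intermediate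
13 | racemic 6-bromo-3-[3-bromo-4-(pivaloyloxy)phenyl]-1,3-dihydroisobenzofuran-4-ol | CC(C)(C)C(=O)Oc1ccc(cc1Br)C1OCc2cc(Br)cc(O)c12 | intermediate
14 | racemic 6-bromo-3-[3-bromo-4-(pivaloyloxy)phenyl]-1,3-dihydroisobenzofuran-4,5-dione | CC(C)(C)C(=O)Oc1ccc(cc1Br)C1OCC2=C1C(=O)C(=O)C(Br)=C2 | intermediate
15 | racemic 6-bromo-3-[3-bromo-4-(pivaloyloxy)phenyl]-1,3-dihydroisobenzofuran-4,5-diol | CC(C)(C)C(=O)Oc1ccc(cc1Br)C1OCc2cc(Br)c(O)c(O)c12 | intermediate
16 | racemic 6-bromo-3-(3-bromo-4-hydroxyphenyl)-1,3-dihydroisobenzofuran-4,5-diol | Oc1ccc(cc1Br)C1OCc2cc(Br)c(O)c(O)c12 | intermediate
17 | 6-bromo-3-(3-bromo-4-hydroxybenzyl)-4-(hydroxymethyl)benzene-1,2-diol (CNP0232913.0) | OCc1cc(Br)c(O)c(O)c1Cc1ccc(O)c(Br)c1 | target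

## Step count and least certain steps

Total step count: 10. Longest linear sequence: 8 steps (steps 1, 2, 5, 6, 7, 8, 9, 10 from aldehyde 1); steps 3 and 4 are the furan branch.

**Step 7 (key step).** The 4-bromofuran is a weaker nucleophile than the furans on which this isomerization is established. If its attack on the gold-bound alkyne is slow, other processes can take over: hydration of the alkyne, 1,5-hydride transfer from the furfurylic CH2 to the activated alkyne with fragmentation of the ether, or residual ionization at the bridge carbon. The fallback closes ring A by a thermal cycloaddition that needs no Lewis acid. It sets out from silyl ether 8. Deprotonation of the alkyne with EtMgBr and formylation with DMF would give racemic 4-[(4-bromofuran-2-yl)methoxy]-4-{3-bromo-4-[(triisopropylsilyl)oxy]phenyl}but-2-ynal F1. On warming in toluene the furan should add across the activated triple bond in an intramolecular Diels–Alder reaction, forming the same C1–C2 and C3–C4 bonds, to give the formyl-substituted 7-oxanorbornadiene F2. With a trace of acid the oxygen bridge would open and the ring aromatize to racemic 6-bromo-3-{3-bromo-4-[(triisopropylsilyl)oxy]phenyl}-5-hydroxy-1,3-dihydroisobenzofuran-4-carbaldehyde F3, which has the hydroxyl on C4 and the formyl group on C3 of ring A. Dakin oxidation (H2O2, NaOH) would exchange the formyl group for hydroxyl and give racemic 6-bromo-3-{3-bromo-4-[(triisopropylsilyl)oxy]phenyl}-1,3-dihydroisobenzofuran-4,5-diol F4. TBAF would then give 16, where the route is rejoined; steps 6 to 9 are bypassed.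

**Step 8.** Oxygen transfer from IBX is fastest on electron-rich phenols and may be slow on a ring that carries bromine. The bromo-ortho-quinone may also add nucleophiles or condense before it is reduced. The fallback replaces oxygen transfer by carbon–carbon bond formation and excision. It sets out from 13. Magnesium-mediated ortho-formylation (MgCl2, Et3N, paraformaldehyde, THF, reflux) is specific for the free ortho carbon C4 and would give racemic 6-bromo-3-[3-bromo-4-(pivaloyloxy)phenyl]-4-hydroxy-1,3-dihydroisobenzofuran-5-carbaldehyde F5; the hindered pivalate is expected to resist acyl transfer to the magnesium phenoxide. Dakin oxidation with alkaline H2O2 would replace the formyl group by hydroxyl, and the same aqueous base would saponify the pivalate. The sequence returns to the route at 16 and bypasses step 9.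

**Step 10.** The product is a para-hydroxybenzylic alcohol. Prolonged contact with acid and silane could ionize its primary C–O bond as well, with over-reduction to a methyl group, or let the diarylmethyl cation alkylate a second molecule. The fallback lowers the donor strength of the C4 oxygen during the reduction. It sets out from 16. Condensation with PhB(OH)2 (toluene, removal of water) would give the cyclic phenylboronate of 16, in which the C3 and C4 oxygens are joined through boron in a 1,3,2-benzodioxaborole, F6. Its boron-bound oxygens are poor donors to ring A, while the para-hydroxyl of ring B stays free to drive the ionization. Et3SiH and TFA would then give the corresponding cyclic phenylboronate of 17, F7, and hydrolysis of the boronate during aqueous work-up would release 17.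

**Step 5 (with step 4).** Furfuryl bromide 7 can self-condense before it is alkylated, and excess base can isomerize the propargylic ether to an allenyl ether. The fallback reverses the polarity of the ether formation and avoids both the halide and the strong base. It sets out from 4 and 6. Acid-catalysed propargylic substitution (FeCl3, 5 mol %, MeCN, rt) would ionize the para-silyloxy-stabilized alcohol 4, and an excess of alcohol 6 would capture the cation at oxygen to give 8 directly. Bromide 7 is not needed and no new compound arises (F0).

## Further compounds

F1 | step 7 | racemic 4-[(4-bromofuran-2-yl)methoxy]-4-{3-bromo-4-[(triisopropylsilyl)oxy]phenyl}but-2-ynal | CC(C)[Si](Oc1ccc(cc1Br)C(C#CC=O)OCc1cc(Br)co1)(C(C)C)C(C)C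
F2 | step 7 | intramolecular Diels–Alder adduct of F1: 7-oxanorbornadiene fused to the dihydrofuran ring, formyl group on the new ring alkene, bromine on the other alkene (racemic, mixture of diastereomers) | CC(C)[Si](Oc1ccc(cc1Br)C1OCC23OC(C(C=O)=C12)C(Br)=C3)(C(C)C)C(C)C
F3 | step 7 | racemic 6-bromo-3-{3-bromo-4-[(triisopropylsilyl)oxy]phenyl}-5-hydroxy-1,3-dihydroisobenzofuran-4-carbaldehyde | CC(C)[Si](Oc1ccc(cc1Br)C1OCc2cc(Br)c(O)c(C=O)c12)(C(C)C)C(C)C
F4 | step 7 | racemic 6-bromo-3-{3-bromo-4-[(triisopropylsilyl)oxy]phenyl}-1,3-dihydroisobenzofuran-4,5-diol | CC(C)[Si](Oc1ccc(cc1Br)C1OCc2cc(Br)c(O)c(O)c12)(C(C)C)C(C)C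
F5 | step 8 | racemic 6-bromo-3-[3-bromo-4-(pivaloyloxy)phenyl]-4-hydroxy-1,3-dihydroisobenzofuran-5-carbaldehyde | CC(C)(C)C(=O)Oc1ccc(cc1Br)C1OCc2cc(Br)c(C=O)c(O)c12
F6 | step 10 | cyclic phenylboronate of 16 (racemic; C3 and C4 oxygens of ring A joined through B–Ph) | Oc1ccc(cc1Br)C1OCc2cc(Br)c3OB(c4ccccc4)Oc3c12
F7 | step 10 | cyclic phenylboronate of 17 (C3 and C4 oxygens of ring A joined through B–Ph) | OCc1cc(Br)c2OB(c3ccccc3)Oc2c1Cc1ccc(O)c(Br)c1
F0 | step 5 | none | none
A1 | alternative 1 | 2,2-dimethyl-5-(trimethylsilyl)-1,3-benzodioxol-4-yl trifluoromethanesulfonate | CC1(C)Oc2ccc([Si](C)(C)C)c(OS(=O)(=O)C(F)(F)F)c2O1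
A2 | alternative 1 | tert-butyl isocyanide | CC(C)(C)[N+]#[C-]
A3 | alternative 1 | 3-bromo-4-methoxybenzaldehyde | COc1ccc(C=O)cc1Br
A4 | alternative 1 | racemic 3-(3-bromo-4-methoxyphenyl)-1-(tert-butylimino)-1,3-dihydroisobenzofuran with an isopropylidene acetal on the C4 and C5 oxygens | CC(C)(C)/N=C1\OC(c2ccc(OC)c(Br)c2)c2c1ccc1OC(C)(C)Oc12
A5 | alternative 2 | methyl 5-bromo-3,4-dimethoxy-2-(3-oxopropyl)benzoate | COC(=O)c1cc(Br)c(OC)c(OC)c1CCC=O
A6 | alternative 2 | methyl vinyl ketone | CC(=O)C=C
A7 | alternative 2 | racemic methyl 5-bromo-3,4-dimethoxy-2-[(4-oxocyclohex-2-en-1-yl)methyl]benzoate | COC(=O)c1cc(Br)c(OC)c(OC)c1CC1CCC(=O)C=C1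
A8 | alternative 3 | 5-(3-bromo-4-methoxyphenyl)pentane-2,3-dione | CC(=O)C(=O)CCc1ccc(OC)c(Br)c1
A9 | alternative 3 | 5-(3-bromo-4-methoxyphenyl)-2,3-bis(trimethylsilyloxy)penta-1,3-diene | C=C(O[Si](C)(C)C)C(O[Si](C)(C)C)=CCc1ccc(OC)c(Br)c1
A10 | alternative 3 | methyl propiolate | COC(=O)C#C
A11 | alternative 3 | racemic methyl 6-(3-bromo-4-methoxybenzyl)-4,5-bis(trimethylsilyloxy)cyclohexa-1,4-diene-1-carboxylate | COC(=O)C1=CCC(O[Si](C)(C)C)=C(O[Si](C)(C)C)C1Cc1ccc(OC)c(Br)c1
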